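**Plan**

- Locants: flavone 1 is the 5-hydroxy-7-methoxychromone carrying ring B (primed); flavone 2 is the apigenin unit (double-primed).
- Retrosynthesis: the three benzyl ethers are removed first. Then the cuts are C4''–C4a'' (Friedel–Crafts acylation), O1''–C2'' (oxa-Michael addition to an arylpropiolate), O1–C2 and C2–C3 of flavone 1 (cyclodehydration, Claisen opening of a lactone) and the biaryl bond C2'–C8'' (Hurtley arylation).
- Forward order of rings: benzo[c]chromenone lactone joining ring B to the phloroglucinol ring, pyranone of flavone 1, aryl vinyl ether on O1'', pyranone ring C of flavone 2, debenzylation.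
- Enabling feature: on ring A of flavone 2, C8a'' (bearing O1'') lies between C8'', which ring B occupies, and the unsubstituted C4a''. An acyl group tethered through O1'' can therefore reach C4a'' only, so the 8''-aryl pattern follows from connectivity and not from a choice between hydroxyls.
- Stereochemistry: the target has no stereocentre. The only stereo-element on the way is the vinyl ether geometry; Z is needed for closure and the E isomer feeds into it by acid equilibration.

Key step: step 8

Assumption: the C2'–C8'' axis has no defined configuration in the target, so none is controlled; the vinyl ether ester and acid are written as the Z isomers, and any E isomer is carried along because it equilibrates under the acid of the key step.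

**Route**

Step 1
Reactants: 1 2-bromo-4-methoxybenzoic acid; 2 phloroglucinol (benzene-1,3,5-triol)
Product: 4 1,3-dihydroxy-9-methoxy-6H-benzo[c]chromen-6-one, via biaryl hydroxy acid 3 (not isolated)
Conditions: 2 (2 equiv), NaOH (aq), 100 °C; then CuSO4 (10 mol%, aq), reflux; HCl work-up
Reagents that add atoms: none
Why: Hurtley reaction, in which the ortho-carboxylate assists copper-catalysed replacement of bromide by the carbon nucleophile of the phloroglucinol anion and hydroxy acid 3 lactonises onto one of its two equivalent flanking hydroxyls, so the symmetry of 2 leaves no regiochemical choice and the lactone marks the oxygen that will become O1''.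

Step 2
Reactants: 4 1,3-dihydroxy-9-methoxy-6H-benzo[c]chromen-6-one
Product: 5 1,3-bis(benzyloxy)-9-methoxy-6H-benzo[c]chromen-6-one
Conditions: BnBr (2.4 equiv), K2CO3 (2.5 equiv), DMF, 60 °C
Reagents that add atoms: benzyl bromide, BrCc1ccccc1
Why: Williamson ether synthesis on the two free, non-chelated phenols should proceed cleanly, while the aryl lactone is inert to carbonate in dry DMF and keeps the third oxygen masked.

Step 3
Reactants: 5 1,3-bis(benzyloxy)-9-methoxy-6H-benzo[c]chromen-6-one; 6 2',6'-dihydroxy-4'-methoxyacetophenone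
Product: 7 1-{2-[2,4-bis(benzyloxy)-6-hydroxyphenyl]-4-methoxyphenyl}-3-(2,6-dihydroxy-4-methoxyphenyl)propane-1,3-dione
Conditions: 6 (1.2 equiv), LiHMDS (5 equiv), THF, −78 to −10 °C; then 5, −78 °C to rt; aq. HCl
Reagents that add atoms: none
Why: Crossed Claisen condensation, in which the lithium polyanion of the o-hydroxyacetophenone is acylated at carbon by the twisted aryl lactone, whose phenoxide leaving group stays in the molecule as the free hydroxyl that later becomes O1''.

Step 4
Reactants: 7 1-{2-[2,4-bis(benzyloxy)-6-hydroxyphenyl]-4-methoxyphenyl}-3-(2,6-dihydroxy-4-methoxyphenyl)propane-1,3-dione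
Product: 9 2-[2-(2,4-bis(benzyloxy)-6-hydroxyphenyl)-4-methoxyphenyl]-5-hydroxy-7-methoxy-4H-chromen-4-one, via 2-hydroxychromanone hemiketal 8 (not isolated)
Conditions: p-TsOH·H2O (10 mol%), toluene, 80 °C
Reagents that add atoms: none
Why: Acid-catalysed cyclodehydration of an o-hydroxyaryl 1,3-diketone (the closing stage of a Baker–Venkataraman-type flavone synthesis), in which either of the two equivalent chelated hydroxyls adds to the carbonyl next to ring B, hemiketal 8 loses water, and the aromatic 4-pyranone should act as the sink into which reversible lactol formation by the biaryl phenol drains.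

Step 5
Reactants: 10 1-(benzyloxy)-4-iodobenzene; 11 ethyl propiolate
Product: 12 ethyl 3-[4-(benzyloxy)phenyl]prop-2-ynoate
Conditions: 11 (1.5 equiv, slow addition), PdCl2(PPh3)2 (2 mol%), CuI (4 mol%), K2CO3 (2 equiv), THF, 65 °C
Reagents that add atoms: none
Why: Sonogashira coupling of an aryl iodide with the terminal ynoate is established when an inorganic base replaces the amine, which would otherwise add to the propiolate.

Step 6
Reactants: 9 2-[2-(2,4-bis(benzyloxy)-6-hydroxyphenyl)-4-methoxyphenyl]-5-hydroxy-7-methoxy-4H-chromen-4-one; 12 ethyl 3-[4-(benzyloxy)phenyl]prop-2-ynoate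
Product: 13 ethyl (Z)-3-[4-(benzyloxy)phenyl]-3-{3,5-bis(benzyloxy)-2-[2-(5-hydroxy-7-methoxy-4-oxo-4H-chromen-2-yl)-5-methoxyphenyl]phenoxy}prop-2-enoate
Conditions: 12 (1.3 equiv), Cs2CO3 (0.3 equiv), DMF, 60 °C
Reagents that add atoms: none
Why: Oxa-Michael addition of the only non-chelated phenoxide to the β-carbon of the arylpropiolate, with anti protonation of the vinyl anion favouring the Z isomer, should be chemoselective because the hydrogen-bonded 5-hydroxyl of flavone 1 is far less acidic and less nucleophilic.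

Step 7
Reactants: 13 ethyl (Z)-3-[4-(benzyloxy)phenyl]-3-{3,5-bis(benzyloxy)-2-[2-(5-hydroxy-7-methoxy-4-oxo-4H-chromen-2-yl)-5-methoxyphenyl]phenoxy}prop-2-enoate
Product: 14 (Z)-3-[4-(benzyloxy)phenyl]-3-{3,5-bis(benzyloxy)-2-[2-(5-hydroxy-7-methoxy-4-oxo-4H-chromen-2-yl)-5-methoxyphenyl]phenoxy}prop-2-enoic acid
Conditions: LiOH·H2O (4 equiv), THF/MeOH/H2O, 40 °C; then 1 M HCl, 0 °C
Reagents that add atoms: lithium hydroxide, [Li+].[OH-]
Why: Saponification of the ethyl ester should leave the vinylogous carbonate intact at this temperature, and the 5-phenoxide formed under the conditions deactivates the pyranone of flavone 1 toward hydroxide.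

Step 8
Reactants: 14 (Z)-3-[4-(benzyloxy)phenyl]-3-{3,5-bis(benzyloxy)-2-[2-(5-hydroxy-7-methoxy-4-oxo-4H-chromen-2-yl)-5-methoxyphenyl]phenoxy}prop-2-enoic acid
Product: 16 5,7-bis(benzyloxy)-2-[4-(benzyloxy)phenyl]-8-[2-(5-hydroxy-7-methoxy-4-oxo-4H-chromen-2-yl)-5-methoxyphenyl]-4H-chromen-4-one, via mixed trifluoroacetic anhydride 15 (not isolated)
Conditions: trifluoroacetic anhydride (TFAA, 3 equiv), CH2Cl2, 0 °C to rt; then MeOH, aq. NaHCO3
Reagents that add atoms: none
Why: Trifluoroacetic anhydride converts acid 14 into mixed anhydride 15, whose acyl carbon (as such or as the acylium ion that the vinylogous aryloxy oxygen stabilises) is attacked by C4a'', the ring carbon ortho to the ether oxygen, and loss of the proton restores the arene and leaves the 4-pyranone with the new C4''–C4a'' bond. The closest known reaction type is the intramolecular Friedel–Crafts acylation by which 3-aryloxycinnamic acids are closed to flavones, together with cycloacylations of aryloxy acids promoted by trifluoroacetic anhydride. Ring C of flavone 2 closes as a six-membered ring by electrophilic aromatic substitution, 6-exo-trig at the acyl carbon, the carbonyl oxygen staying outside the ring. No stereocentre is formed; closure needs the Z alkene, and the trifluoroacetic acid released equilibrates the push–pull alkene by reversible protonation at the α-carbon so that E material drains through the Z isomer. The selectivity required is site selectivity on the phloroglucinol ring and the substrate provides it, since of the two carbons ortho to O1'' only C4a'' is free (C8'' carries ring B) and C6'' is out of reach of the tether. The ring attacked is a 1,3,5-trioxygenated arene, so activation without a Lewis acid at 0 °C to room temperature should suffice and should spare the benzyl ethers, flavone 1 and its chelated hydroxyl.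

Step 9
Reactants: 16 5,7-bis(benzyloxy)-2-[4-(benzyloxy)phenyl]-8-[2-(5-hydroxy-7-methoxy-4-oxo-4H-chromen-2-yl)-5-methoxyphenyl]-4H-chromen-4-one
Product: 17 5,7-dihydroxy-8-[2-(5-hydroxy-7-methoxy-4-oxo-4H-chromen-2-yl)-5-methoxyphenyl]-2-(4-hydroxyphenyl)-4H-chromen-4-one (target)
Conditions: H2 (1 atm), 10% Pd/C, THF/MeOH, rt
Reagents that add atoms: none
Why: Hydrogenolysis of the three aryl benzyl ethers over palladium on carbon should be faster than reduction of the flavone C2–C3 double bonds and leaves the two methyl ethers untouched.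

**Compound list**

1 | 2-bromo-4-methoxybenzoic acid | COc1ccc(C(=O)O)c(Br)c1 | starting material
2 | phloroglucinol (benzene-1,3,5-triol) | Oc1cc(O)cc(O)c1 | starting material
3 | 4-methoxy-2-(2,4,6-trihydroxyphenyl)benzoic acid (biaryl hydroxy acid, not isolated) | COc1ccc(C(=O)O)c(-c2c(O)cc(O)cc2O)c1 | intermediate
4 | 1,3-dihydroxy-9-methoxy-6H-benzo[c]chromen-6-one | COc1ccc2c(c1)-c1c(O)cc(O)cc1OC2=O | intermediate
5 | 1,3-bis(benzyloxy)-9-methoxy-6H-benzo[c]chromen-6-one | COc1ccc2c(c1)-c1c(OCc3ccccc3)cc(OCc3ccccc3)cc1OC2=O | intermediate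
6 | 2',6'-dihydroxy-4'-methoxyacetophenone | CC(=O)c1c(O)cc(OC)cc1O | starting material
7 | 1-{2-[2,4-bis(benzyloxy)-6-hydroxyphenyl]-4-methoxyphenyl}-3-(2,6-dihydroxy-4-methoxyphenyl)propane-1,3-dione | COc1cc(O)c(C(=O)CC(=O)c2ccc(OC)cc2-c2c(O)cc(OCc3ccccc3)cc2OCc2ccccc2)c(O)c1 | intermediate
8 | 2-{2-[2,4-bis(benzyloxy)-6-hydroxyphenyl]-4-methoxyphenyl}-2,5-dihydroxy-7-methoxy-2,3-dihydro-4H-chromen-4-one (racemic hemiketal, not isolated) | COc1cc(O)c2C(=O)CC(O)(c3ccc(OC)cc3-c3c(O)cc(OCc4ccccc4)cc3OCc3ccccc3)Oc2c1 | intermediate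
9 | 2-[2-(2,4-bis(benzyloxy)-6-hydroxyphenyl)-4-methoxyphenyl]-5-hydroxy-7-methoxy-4H-chromen-4-one | COc1ccc(-c2cc(=O)c3c(O)cc(OC)cc3o2)c(-c2c(O)cc(OCc3ccccc3)cc2OCc2ccccc2)c1 | intermediate
10 | 1-(benzyloxy)-4-iodobenzene | Ic1ccc(OCc2ccccc2)cc1 | starting material
11 | ethyl propiolate | C#CC(=O)OCC | starting material
12 | ethyl 3-[4-(benzyloxy)phenyl]prop-2-ynoate | CCOC(=O)C#Cc1ccc(OCc2ccccc2)cc1 | intermediate
13 | ethyl (Z)-3-[4-(benzyloxy)phenyl]-3-{3,5-bis(benzyloxy)-2-[2-(5-hydroxy-7-methoxy-4-oxo-4H-chromen-2-yl)-5-methoxyphenyl]phenoxy}prop-2-enoate | CCOC(=O)/C=C(\Oc1cc(OCc2ccccc2)cc(OCc2ccccc2)c1-c1cc(OC)ccc1-c1cc(=O)c2c(O)cc(OC)cc2o1)c1ccc(OCc2ccccc2)cc1 | intermediate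
14 | (Z)-3-[4-(benzyloxy)phenyl]-3-{3,5-bis(benzyloxy)-2-[2-(5-hydroxy-7-methoxy-4-oxo-4H-chromen-2-yl)-5-methoxyphenyl]phenoxy}prop-2-enoic acid | OC(=O)/C=C(\Oc1cc(OCc2ccccc2)cc(OCc2ccccc2)c1-c1cc(OC)ccc1-c1cc(=O)c2c(O)cc(OC)cc2o1)c1ccc(OCc2ccccc2)cc1 | intermediate
15 | mixed anhydride of acid 14 with trifluoroacetic acid (Z, not isolated) | FC(F)(F)C(=O)OC(=O)/C=C(\Oc1cc(OCc2ccccc2)cc(OCc2ccccc2)c1-c1cc(OC)ccc1-c1cc(=O)c2c(O)cc(OC)cc2o1)c1ccc(OCc2ccccc2)cc1 | intermediate
16 | 5,7-bis(benzyloxy)-2-[4-(benzyloxy)phenyl]-8-[2-(5-hydroxy-7-methoxy-4-oxo-4H-chromen-2-yl)-5-methoxyphenyl]-4H-chromen-4-one | COc1ccc(-c2cc(=O)c3c(O)cc(OC)cc3o2)c(-c2c(OCc4ccccc4)cc(OCc4ccccc4)c3c(=O)cc(-c4ccc(OCc5ccccc5)cc4)oc23)c1 | intermediate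
17 | 5,7-dihydroxy-8-[2-(5-hydroxy-7-methoxy-4-oxo-4H-chromen-2-yl)-5-methoxyphenyl]-2-(4-hydroxyphenyl)-4H-chromen-4-one | COc1ccc(-c2cc(=O)c3c(O)cc(OC)cc3o2)c(-c2c(O)cc(O)c3c(=O)cc(-c4ccc(O)cc4)oc23)c1 | target

**Step count**

Total step count: 9. Longest linear sequence: 8 steps (steps 1–4 and 6–9, from 1 and 2 to 17); step 5 prepares 12 in a side branch.

**Steps most likely to fail**

Step 6. The conjugate addition may stall, because the phenoxide sits next to the biaryl axis and the acceptor is an electron-rich β-aryl ynoate. On prolonged heating with base the same phenoxide may instead add to C2 of flavone 1 and open its pyranone. The fallback sets out from 10 and 9 and returns at 14, using an acceptor at the aldehyde oxidation level that reacts at room temperature. Sonogashira coupling of 10 with propargyl alcohol (PdCl2(PPh3)2, CuI, Et3N) would give 3-[4-(benzyloxy)phenyl]prop-2-yn-1-ol F1. Oxidation with MnO2 in CH2Cl2 would give 3-[4-(benzyloxy)phenyl]prop-2-ynal F2. Phenol 9 should add to this ynal under catalysis by a weak tertiary amine (N-methylmorpholine, CH2Cl2, rt) to give (Z)-3-[4-(benzyloxy)phenyl]-3-{3,5-bis(benzyloxy)-2-[2-(5-hydroxy-7-methoxy-4-oxo-4H-chromen-2-yl)-5-methoxyphenyl]phenoxy}prop-2-enal F3. Pinnick oxidation (NaClO2, NaH2PO4, 2-methyl-2-butene, t-BuOH/THF/H2O) would then deliver acid 14 directly, so the saponification is bypassed as well.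

Step 4. Ring closure may run through the wrong hydroxyl: the biaryl phenol can add to the same carbonyl, and dehydration of that lactol would divert material to a 6-ylidene-benzo[c]chromene. Acid-induced loss or migration of benzyl groups is a second hazard. The fallback sets out from 5 and returns at 13, changing the order of events so that the biaryl oxygen is already a vinyl ether when the diketone is cyclised.
- Aminolysis of lactone 5 with N,O-dimethylhydroxylamine hydrochloride and AlMe3 (CH2Cl2) would give 2-[2,4-bis(benzyloxy)-6-hydroxyphenyl]-N,4-dimethoxy-N-methylbenzamide F4.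
- Oxa-Michael addition to 12 under the conditions of step 6 would give ethyl (Z)-3-[4-(benzyloxy)phenyl]-3-{3,5-bis(benzyloxy)-2-[5-methoxy-2-(methoxy(methyl)carbamoyl)phenyl]phenoxy}prop-2-enoate F5.
- Acylation of the lithium polyanion of 6 (LiHMDS, THF) by the Weinreb amide would give ethyl (Z)-3-[4-(benzyloxy)phenyl]-3-{3,5-bis(benzyloxy)-2-[2-(3-(2,6-dihydroxy-4-methoxyphenyl)-3-oxopropanoyl)-5-methoxyphenyl]phenoxy}prop-2-enoate F6.
- p-TsOH in toluene would cyclise F6, now through a chelated hydroxyl only, to ester 13.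

Step 3. Conversion may be poor because the lithium polyanion aggregates or precipitates in THF, and acylation at oxygen may compete with acylation at carbon. The fallback sets out from 6 and 5 and returns at 9, replacing the polyanion by the mono-enolate of a protected ketone. Treatment of 6 with MOMCl and NaH in DMF would give 1-[4-methoxy-2,6-bis(methoxymethoxy)phenyl]ethanone F7. Its lithium enolate (LiHMDS, 2.2 equiv, THF, −78 °C to rt) should open lactone 5 to 1-{2-[2,4-bis(benzyloxy)-6-hydroxyphenyl]-4-methoxyphenyl}-3-[4-methoxy-2,6-bis(methoxymethoxy)phenyl]propane-1,3-dione F8. HCl in MeOH/THF at 50 °C would remove both acetals and cyclodehydrate in the same operation to phenol 9.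

**Further compounds**

F1 | step 6 | 3-[4-(benzyloxy)phenyl]prop-2-yn-1-ol | OCC#Cc1ccc(OCc2ccccc2)cc1
F2 | step 6 | 3-[4-(benzyloxy)phenyl]prop-2-ynal | O=CC#Cc1ccc(OCc2ccccc2)cc1
F3 | step 6 | (Z)-3-[4-(benzyloxy)phenyl]-3-{3,5-bis(benzyloxy)-2-[2-(5-hydroxy-7-methoxy-4-oxo-4H-chromen-2-yl)-5-methoxyphenyl]phenoxy}prop-2-enal | O=C/C=C(\Oc1cc(OCc2ccccc2)cc(OCc2ccccc2)c1-c1cc(OC)ccc1-c1cc(=O)c2c(O)cc(OC)cc2o1)c1ccc(OCc2ccccc2)cc1
F4 | step 4 | 2-[2,4-bis(benzyloxy)-6-hydroxyphenyl]-N,4-dimethoxy-N-methylbenzamide | CON(C)C(=O)c1ccc(OC)cc1-c1c(O)cc(OCc2ccccc2)cc1OCc1ccccc1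
F5 | step 4 | ethyl (Z)-3-[4-(benzyloxy)phenyl]-3-{3,5-bis(benzyloxy)-2-[5-methoxy-2-(methoxy(methyl)carbamoyl)phenyl]phenoxy}prop-2-enoate | CCOC(=O)/C=C(\Oc1cc(OCc2ccccc2)cc(OCc2ccccc2)c1-c1cc(OC)ccc1C(=O)N(C)OC)c1ccc(OCc2ccccc2)cc1
F6 | step 4 | ethyl (Z)-3-[4-(benzyloxy)phenyl]-3-{3,5-bis(benzyloxy)-2-[2-(3-(2,6-dihydroxy-4-methoxyphenyl)-3-oxopropanoyl)-5-methoxyphenyl]phenoxy}prop-2-enoate | CCOC(=O)/C=C(\Oc1cc(OCc2ccccc2)cc(OCc2ccccc2)c1-c1cc(OC)ccc1C(=O)CC(=O)c1c(O)cc(OC)cc1O)c1ccc(OCc2ccccc2)cc1
F7 | step 3 | 1-[4-methoxy-2,6-bis(methoxymethoxy)phenyl]ethanone | CC(=O)c1c(OCOC)cc(OC)cc1OCOC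
F8 | step 3 | 1-{2-[2,4-bis(benzyloxy)-6-hydroxyphenyl]-4-methoxyphenyl}-3-[4-methoxy-2,6-bis(methoxymethoxy)phenyl]propane-1,3-dione | COCOc1cc(OC)cc(OCOC)c1C(=O)CC(=O)c1ccc(OC)cc1-c1c(O)cc(OCc2ccccc2)cc1OCc1ccccc1
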